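**Plan**

1. Cuts: (a) in the bromocyclohexanol ring the C-2′–C-3′ bond, together with C-4′–Br and C-1′–O (bromonium-initiated cation–olefin cyclisation, the cation trapped by a Boc group on O-α); (b) C-α–C-1′ (2-lithio-1,5-diene + Weinreb amide, then C=O reduction) and C-4–CH3 (organocerium + ketone); (c) in the hydrindane C-2–C-3 (ester-enolate alkylation), C-7a–C-1 (enolate allylation), C-3a–C-3 (Mukaiyama–Michael) and C-7–Br (from C=O).
2. Enabling feature: in the bromocyclohexanol ring C-4′H(Br) is bonded to the gem-dimethyl carbon C-3′, which is linked through C-2′H2 to the oxygenated, fully substituted C-1′. This is the imprint of Br+ on a Me2C=CH terminus captured by the CH2 end of a 1,1-disubstituted alkene; the vicinal secondary OH on C-α can carry the carbonate that traps the C-1′ cation.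
3. Forward order: the six-membered ring of the hydrindane is bought (enone ketal 1); its substituents are set, the cyclopentane is closed trans by alkylation, the acyclic diene is attached, and the bromocyclohexane (with a temporary cyclic carbonate) is closed last. Ketal hydrolysis and methyl addition, which also removes the carbonate, finish the route.
4. Stereochemistry: C-3a by catalytic asymmetric Mukaiyama–Michael addition; C-7a by anti allylation; C-7 by Selectride reduction and Appel inversion; C-3 thermodynamically; C-α by Felkin–Anh (Luche) reduction; C-4′ by a chiral Lewis-base bromonium donor; C-1′ by chair cyclisation with axial carbonate capture; C-4 by equatorial methyl addition.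

Key step: step 15

Remark (locants): C-1 to C-7a are the hydrindane carbons of the target (inden-4-ol numbering), C-α is the exocyclic carbinol carbon, and C-1′ to C-6′ are the cyclohexane carbons (C-1′ carbinol, C-3′ CMe2, C-4′ CHBr). Intermediates are named with their own IUPAC locants.
Assumption: 1, 4 and 14 are taken as commercial; the sense of induction of the two chiral catalysts (steps 3 and 15) is set by choice of the antipode, and the face that has to be attacked is stated in each step. Reagents, catalysts and solvents are not numbered.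

**Route**

Step 1
Reactants: 1 1,4-dioxaspiro[4.5]dec-6-en-8-one
Product: 2 7-iodo-1,4-dioxaspiro[4.5]dec-6-en-8-one
Conditions: I2, pyridine/CH2Cl2 (1:1), 0 °C to rt
Reagents that add atoms: iodine, II
Why: α-Iodination of a cyclic enone by pyridine conjugate addition, iodination and elimination (the iodine–pyridine protocol) should give the 2-iodoenone without touching the ketal.

Step 2
Reactants: 2 7-iodo-1,4-dioxaspiro[4.5]dec-6-en-8-one
Product: 3 7-methyl-1,4-dioxaspiro[4.5]dec-6-en-8-one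
Conditions: Me4Sn, Pd2(dba)3 (2.5 mol %), AsPh3, CuI, NMP, 60 °C
Reagents that add atoms: tetramethylstannane, C[Sn](C)(C)C
Why: Stille cross-coupling of the vinylic C–I bond, a standard way to α-alkylate enones through their α-iodo derivatives, should install the methyl group regiospecifically.

Step 3
Reactants: 3 7-methyl-1,4-dioxaspiro[4.5]dec-6-en-8-one; 4 tert-butyl[(1-methoxyethenyl)oxy]dimethylsilane
Product: 5 methyl 2-[(6S)-8-{[tert-butyl(dimethyl)silyl]oxy}-7-methyl-1,4-dioxaspiro[4.5]dec-7-en-6-yl]acetate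
Conditions: chiral o-tolyl oxazaborolidinium triflimide (diphenylprolinol-derived, 20 mol %, antipode for Si-face attack at C-6), Ph3PO (25 mol %), toluene, −20 °C
Reagents that add atoms: none
Why: A Mukaiyama–Michael addition catalysed by a chiral oxazaborolidinium Lewis acid, a reaction type established for silyl ketene acetals and cyclic enones, should add the acetate unit to the Si face of C-6 (setting 6S, the later C-3a) and deliver the regiodefined tetrasubstituted silyl enol ether by silyl transfer.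

Step 4
Reactants: 5 methyl 2-[(6S)-8-{[tert-butyl(dimethyl)silyl]oxy}-7-methyl-1,4-dioxaspiro[4.5]dec-7-en-6-yl]acetate
Product: 6 methyl 2-[(6S,7S)-7-methyl-8-oxo-7-(prop-2-en-1-yl)-1,4-dioxaspiro[4.5]decan-6-yl]acetate
Conditions: diallyl carbonate, Pd2(dba)3 (2.5 mol %), dppe (6 mol %), Bu4N Ph3SiF2 (35 mol %), THF, 25–40 °C
Reagents that add atoms: diallyl carbonate, C=CCOC(=O)OCC=C
Why: Fluoride-triggered Pd-catalysed Tsuji allylation of the silyl enol ether should alkylate C-7 regiospecifically, the allyl group entering anti to the neighbouring pseudo-axial CH2CO2Me group (A1,2 strain), which sets the quaternary centre (7S) with the two carbon chains trans.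

Step 5
Reactants: 6 methyl 2-[(6S,7S)-7-methyl-8-oxo-7-(prop-2-en-1-yl)-1,4-dioxaspiro[4.5]decan-6-yl]acetate
Product: 7 methyl 2-[(6S,7S,8R)-8-hydroxy-7-methyl-7-(prop-2-en-1-yl)-1,4-dioxaspiro[4.5]decan-6-yl]acetate
Conditions: K-Selectride, THF, −78 °C; H2O
Reagents that add atoms: none
Why: A bulky trialkylborohydride should follow the equatorial trajectory in the chair that carries both chains equatorial and the C-7 methyl axial, as in 4,4-disubstituted 3-oxo terpenoids, and give the axial (8R) alcohol trans to the methyl group.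

Step 6
Reactants: 7 methyl 2-[(6S,7S,8R)-8-hydroxy-7-methyl-7-(prop-2-en-1-yl)-1,4-dioxaspiro[4.5]decan-6-yl]acetate
Product: 8 methyl 2-[(6S,7S,8S)-8-bromo-7-methyl-7-(prop-2-en-1-yl)-1,4-dioxaspiro[4.5]decan-6-yl]acetate
Conditions: CBr4, PPh3, toluene, 0 to 50 °C
Reagents that add atoms: carbon tetrabromide, BrC(Br)(Br)Br
Why: The Appel reaction proceeds by SN2 attack of bromide on the axial oxyphosphonium ion with inversion, the known way to turn an axial carbinol next to a quaternary carbon into the equatorial bromide, and should give the (8S) bromide cis to the methyl group.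

Step 7
Reactants: 8 methyl 2-[(6S,7S,8S)-8-bromo-7-methyl-7-(prop-2-en-1-yl)-1,4-dioxaspiro[4.5]decan-6-yl]acetate
Product: 10 methyl 2-[(6S,7S,8S)-8-bromo-7-(2-hydroxyethyl)-7-methyl-1,4-dioxaspiro[4.5]decan-6-yl]acetate, via aldehyde 9 (not isolated)
Conditions: O3, CH2Cl2/MeOH, −78 °C; then NaBH4, −78 to 0 °C
Reagents that add atoms: ozone, [O-][O+]=O
Why: Ozonolysis of the only alkene with borohydride work-up should shorten the allyl group to a 2-hydroxyethyl group while ester, ketal and secondary bromide stay intact.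

Step 8
Reactants: 10 methyl 2-[(6S,7S,8S)-8-bromo-7-(2-hydroxyethyl)-7-methyl-1,4-dioxaspiro[4.5]decan-6-yl]acetate
Product: 11 methyl 2-[(6S,7S,8S)-8-bromo-7-(2-iodoethyl)-7-methyl-1,4-dioxaspiro[4.5]decan-6-yl]acetate
Conditions: I2, PPh3, imidazole, CH2Cl2, 0 °C
Reagents that add atoms: iodine, II
Why: Appel-type iodination of the unhindered primary alcohol should give the primary iodide needed for ring closure.

Step 9
Reactants: 11 methyl 2-[(6S,7S,8S)-8-bromo-7-(2-iodoethyl)-7-methyl-1,4-dioxaspiro[4.5]decan-6-yl]acetate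
Product: 12 methyl (3′R,3a′S,7′S,7a′S)-7′-bromo-7a′-methyloctahydrospiro[1,3-dioxolane-2,4′-indene]-3′-carboxylate
Conditions: KHMDS, THF, −78 to 0 °C; then NaOMe (cat.), MeOH, 23 °C
Reagents that add atoms: none
Why: Intramolecular 5-exo-tet alkylation of the ester enolate by the primary iodide should close the cyclopentane between the two trans, diequatorial chains (hence trans ring fusion), and methoxide equilibration should leave the ester at C-3′ trans to the C-4′ ketal carbon (3′R).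

Step 10
Reactants: 12 methyl (3′R,3a′S,7′S,7a′S)-7′-bromo-7a′-methyloctahydrospiro[1,3-dioxolane-2,4′-indene]-3′-carboxylate
Product: 13 (3′R,3a′S,7′S,7a′S)-7′-bromo-N-methoxy-N,7a′-dimethyloctahydrospiro[1,3-dioxolane-2,4′-indene]-3′-carboxamide
Conditions: MeNH(OMe)·HCl, i-PrMgCl, THF, −20 to 0 °C
Reagents that add atoms: N,O-dimethylhydroxylamine hydrochloride, CNOC.Cl
Why: Aminolysis of the methyl ester with the chloromagnesium amide of N,O-dimethylhydroxylamine (Weinreb amide formation) is reliable for hindered esters and tolerates the ketal and the secondary bromide.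

Step 11
Reactants: 14 6-methylhept-5-en-2-one
Product: 15 N′-(6-methylhept-5-en-2-ylidene)-2,4,6-tri(propan-2-yl)benzenesulfonohydrazide
Conditions: 2,4,6-triisopropylbenzenesulfonyl hydrazide, MeOH, cat. HCl, 23 °C
Reagents that add atoms: 2,4,6-triisopropylbenzenesulfonyl hydrazide, NNS(=O)(=O)c1c(C(C)C)cc(C(C)C)cc1C(C)C
Why: Condensation of the methyl ketone with the arylsulfonyl hydrazide should give the trisylhydrazone needed for the Shapiro reaction.

Step 12
Reactants: 15 N′-(6-methylhept-5-en-2-ylidene)-2,4,6-tri(propan-2-yl)benzenesulfonohydrazide; 13 (3′R,3a′S,7′S,7a′S)-7′-bromo-N-methoxy-N,7a′-dimethyloctahydrospiro[1,3-dioxolane-2,4′-indene]-3′-carboxamide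
Product: 17 1-[(3′R,3a′S,7′S,7a′S)-7′-bromo-7a′-methyloctahydrospiro[1,3-dioxolane-2,4′-inden]-3′-yl]-6-methyl-2-methylidenehept-5-en-1-one, via vinyllithium 16 (not isolated)
Conditions: 15, n-BuLi (2 equiv per 15), THF, −78 to 0 °C; then 13, −78 to −20 °C; aq NH4Cl
Reagents that add atoms: none
Why: The Shapiro reaction (deprotonation on the methyl side, loss of sulfinate and N2) should give the 2-lithio-1-alkene, whose addition to the Weinreb amide stops at the ketone through the chelated tetrahedral intermediate, so the whole C8 side chain is joined in one operation.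

Step 13
Reactants: 17 1-[(3′R,3a′S,7′S,7a′S)-7′-bromo-7a′-methyloctahydrospiro[1,3-dioxolane-2,4′-inden]-3′-yl]-6-methyl-2-methylidenehept-5-en-1-one
Product: 18 (1R)-1-[(3′R,3a′S,7′S,7a′S)-7′-bromo-7a′-methyloctahydrospiro[1,3-dioxolane-2,4′-inden]-3′-yl]-6-methyl-2-methylidenehept-5-en-1-ol
Conditions: NaBH4, CeCl3·7H2O, MeOH, −78 °C
Reagents that add atoms: none
Why: Luche 1,2-reduction should attack the carbonyl in the Felkin–Anh sense, anti to the C-3′–C-3a′ bond of the neighbouring ring stereocentre, which gives the (R)-configured allylic alcohol (C-α).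

Step 14
Reactants: 18 (1R)-1-[(3′R,3a′S,7′S,7a′S)-7′-bromo-7a′-methyloctahydrospiro[1,3-dioxolane-2,4′-inden]-3′-yl]-6-methyl-2-methylidenehept-5-en-1-ol
Product: 19 tert-butyl (1R)-1-[(3′R,3a′S,7′S,7a′S)-7′-bromo-7a′-methyloctahydrospiro[1,3-dioxolane-2,4′-inden]-3′-yl]-6-methyl-2-methylidenehept-5-en-1-yl carbonate
Conditions: Boc2O, DMAP (0.2 equiv), MeCN, 23 °C
Reagents that add atoms: di-tert-butyl dicarbonate, CC(C)(C)OC(=O)OC(=O)OC(C)(C)C
Why: DMAP-catalysed acylation with Boc2O should convert the only hydroxyl group into the tert-butyl carbonate that serves as the internal oxygen nucleophile of the next step.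

Step 15
Reactants: 19 tert-butyl (1R)-1-[(3′R,3a′S,7′S,7a′S)-7′-bromo-7a′-methyloctahydrospiro[1,3-dioxolane-2,4′-inden]-3′-yl]-6-methyl-2-methylidenehept-5-en-1-yl carbonate
Product: 20 (4R,5R,8S)-8-bromo-4-[(3′R,3a′S,7′S,7a′S)-7′-bromo-7a′-methyloctahydrospiro[1,3-dioxolane-2,4′-inden]-3′-yl]-7,7-dimethyl-1,3-dioxaspiro[4.5]decan-2-one
Conditions: NBS, chiral BINOL-derived thiophosphoramide Lewis base (10 mol %, antipode for Si-face bromine delivery), toluene/CH2Cl2, −78 to −40 °C
Reagents that add atoms: N-bromosuccinimide, O=C1CCC(=O)N1Br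
Why: Proposed new method: the Lewis base–Br+ complex formed from NBS should brominate the electron-rich Me2C=CH alkene on the Si face of its CH carbon, the CH2 end of the 1,1-disubstituted alkene opens the bromonium ion at the tertiary carbon (C-2′–C-3′ bond), and the tertiary C-1′ cation is captured by the Boc carbonyl oxygen, loss of isobutene giving the cyclic carbonate; the closest known reaction types are the Lewis-base-catalysed enantioselective bromonium-initiated cyclisation of geranyl-type polyenes onto arenes and the capture of cations by tert-butyl carbonates in halo-carbonate formation, neither shown for a 1,1-disubstituted alkene relaying to a carbonate. The carbocycle closes 6-endo-trig (both alkene carbons end in the ring, Markovnikov opening of the bromonium ion) and the 1,3-dioxolan-2-one closes 5-exo-trig. C-4′ (S) is set by the catalyst alone, because the substrate stereocentres are too remote to bias the prenyl terminus. C-1′ (R) should follow from a chair transition state with bromine equatorial in which the tethered carbonate adds along the axial direction, so that the bulky C-α stays equatorial and the hydrindanyl group of the (R)-configured C-α lies over C-6′, away from the gem-dimethyl carbon; capture is reversible until isobutene is lost, which funnels material to this more stable spiro isomer. The step needs chemoselectivity for the trisubstituted alkene (the other alkene is 1,1-disubstituted and deactivated by the allylic carbonate), the absence of a competing hydroxyl (C-4 is still a ketal, so no bridging ether can form) and suppression of elimination or 1,2-hydride shift, which the neighbouring carbonate secures.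

Step 16
Reactants: 20 (4R,5R,8S)-8-bromo-4-[(3′R,3a′S,7′S,7a′S)-7′-bromo-7a′-methyloctahydrospiro[1,3-dioxolane-2,4′-inden]-3′-yl]-7,7-dimethyl-1,3-dioxaspiro[4.5]decan-2-one
Product: 21 (3R,3aS,7S,7aS)-7-bromo-3-[(4R,5R,8S)-8-bromo-7,7-dimethyl-2-oxo-1,3-dioxaspiro[4.5]decan-4-yl]-7a-methyloctahydro-4H-inden-4-one
Conditions: 1 M HCl, THF, 40 °C
Reagents that add atoms: water, O
Why: Acid-catalysed hydrolysis of the dioxolane should free the C-4 ketone while the cyclic carbonate and both bromides are stable to aqueous acid, the mild conditions keeping enolisation toward C-3a (trans ring fusion) slow.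

Step 17
Reactants: 21 (3R,3aS,7S,7aS)-7-bromo-3-[(4R,5R,8S)-8-bromo-7,7-dimethyl-2-oxo-1,3-dioxaspiro[4.5]decan-4-yl]-7a-methyloctahydro-4H-inden-4-one
Product: 23 (3R,3aS,4R,7S,7aS)-7-bromo-3-{(R)-[(1R,4S)-4-bromo-1-hydroxy-3,3-dimethylcyclohexyl](hydroxy)methyl}-4,7a-dimethyloctahydro-1H-inden-4-ol, via carbinol carbonate 22 (not isolated)
Conditions: MeLi/CeCl3 (MeCeCl2, 6 equiv), THF, −78 to 0 °C; aq NH4Cl
Reagents that add atoms: methyllithium, [Li]C
Why: The non-basic organocerium reagent should add to the C-4 ketone along the equatorial trajectory, because the axial face is blocked by the 1,3-diaxial angular methyl, giving the axial tertiary alcohol (4R), and the excess reagent should then cleave the cyclic carbonate to the diol (its carbonyl carbon leaving as tert-butanol) without enolisation or attack on the bromides.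

**Compound list**

1 | 1,4-dioxaspiro[4.5]dec-6-en-8-one | O=C1C=CC2(CC1)OCCO2 | starting material
2 | 7-iodo-1,4-dioxaspiro[4.5]dec-6-en-8-one | O=C1CCC2(C=C1I)OCCO2 | intermediate
3 | 7-methyl-1,4-dioxaspiro[4.5]dec-6-en-8-one | CC1=CC2(CCC1=O)OCCO2 | intermediate
4 | tert-butyl[(1-methoxyethenyl)oxy]dimethylsilane | C=C(OC)O[Si](C)(C)C(C)(C)C | starting material
5 | methyl 2-[(6S)-8-{[tert-butyl(dimethyl)silyl]oxy}-7-methyl-1,4-dioxaspiro[4.5]dec-7-en-6-yl]acetate | COC(=O)C[C@@H]1C2(OCCO2)CCC(O[Si](C)(C)C(C)(C)C)=C1C | intermediate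
6 | methyl 2-[(6S,7S)-7-methyl-8-oxo-7-(prop-2-en-1-yl)-1,4-dioxaspiro[4.5]decan-6-yl]acetate | COC(=O)C[C@@H]1C2(OCCO2)CCC(=O)[C@@]1(C)CC=C | intermediate
7 | methyl 2-[(6S,7S,8R)-8-hydroxy-7-methyl-7-(prop-2-en-1-yl)-1,4-dioxaspiro[4.5]decan-6-yl]acetate | COC(=O)C[C@@H]1C2(OCCO2)CC[C@@H](O)[C@@]1(C)CC=C | intermediate
8 | methyl 2-[(6S,7S,8S)-8-bromo-7-methyl-7-(prop-2-en-1-yl)-1,4-dioxaspiro[4.5]decan-6-yl]acetate | COC(=O)C[C@@H]1C2(OCCO2)CC[C@H](Br)[C@@]1(C)CC=C | intermediate
9 | methyl 2-[(6S,7S,8S)-8-bromo-7-methyl-7-(2-oxoethyl)-1,4-dioxaspiro[4.5]decan-6-yl]acetate | COC(=O)C[C@@H]1C2(OCCO2)CC[C@H](Br)[C@@]1(C)CC=O | intermediate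
10 | methyl 2-[(6S,7S,8S)-8-bromo-7-(2-hydroxyethyl)-7-methyl-1,4-dioxaspiro[4.5]decan-6-yl]acetate | COC(=O)C[C@@H]1C2(OCCO2)CC[C@H](Br)[C@@]1(C)CCO | intermediate
11 | methyl 2-[(6S,7S,8S)-8-bromo-7-(2-iodoethyl)-7-methyl-1,4-dioxaspiro[4.5]decan-6-yl]acetate | COC(=O)C[C@@H]1C2(OCCO2)CC[C@H](Br)[C@@]1(C)CCI | intermediate
12 | methyl (3′R,3a′S,7′S,7a′S)-7′-bromo-7a′-methyloctahydrospiro[1,3-dioxolane-2,4′-indene]-3′-carboxylate | COC(=O)[C@@H]1CC[C@]2(C)[C@@H](Br)CCC3(OCCO3)[C@@H]12 | intermediate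
13 | (3′R,3a′S,7′S,7a′S)-7′-bromo-N-methoxy-N,7a′-dimethyloctahydrospiro[1,3-dioxolane-2,4′-indene]-3′-carboxamide | CON(C)C(=O)[C@@H]1CC[C@]2(C)[C@@H](Br)CCC3(OCCO3)[C@@H]12 | intermediate
14 | 6-methylhept-5-en-2-one | CC(=O)CCC=C(C)C | starting material
15 | N′-(6-methylhept-5-en-2-ylidene)-2,4,6-tri(propan-2-yl)benzenesulfonohydrazide | CC(CCC=C(C)C)=NNS(=O)(=O)c1c(C(C)C)cc(C(C)C)cc1C(C)C | intermediate
16 | (6-methylhepta-1,5-dien-2-yl)lithium | [Li]C(=C)CCC=C(C)C | intermediate
17 | 1-[(3′R,3a′S,7′S,7a′S)-7′-bromo-7a′-methyloctahydrospiro[1,3-dioxolane-2,4′-inden]-3′-yl]-6-methyl-2-methylidenehept-5-en-1-one | C=C(CCC=C(C)C)C(=O)[C@@H]1CC[C@]2(C)[C@@H](Br)CCC3(OCCO3)[C@@H]12 | intermediate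
18 | (1R)-1-[(3′R,3a′S,7′S,7a′S)-7′-bromo-7a′-methyloctahydrospiro[1,3-dioxolane-2,4′-inden]-3′-yl]-6-methyl-2-methylidenehept-5-en-1-ol | C=C(CCC=C(C)C)[C@H](O)[C@@H]1CC[C@]2(C)[C@@H](Br)CCC3(OCCO3)[C@@H]12 | intermediate
19 | tert-butyl (1R)-1-[(3′R,3a′S,7′S,7a′S)-7′-bromo-7a′-methyloctahydrospiro[1,3-dioxolane-2,4′-inden]-3′-yl]-6-methyl-2-methylidenehept-5-en-1-yl carbonate | C=C(CCC=C(C)C)[C@H](OC(=O)OC(C)(C)C)[C@@H]1CC[C@]2(C)[C@@H](Br)CCC3(OCCO3)[C@@H]12 | intermediate
20 | (4R,5R,8S)-8-bromo-4-[(3′R,3a′S,7′S,7a′S)-7′-bromo-7a′-methyloctahydrospiro[1,3-dioxolane-2,4′-inden]-3′-yl]-7,7-dimethyl-1,3-dioxaspiro[4.5]decan-2-one | CC1(C)C[C@]2(OC(=O)O[C@@H]2[C@@H]3CC[C@]4(C)[C@@H](Br)CCC5(OCCO5)[C@@H]34)CC[C@@H]1Br | intermediate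
21 | (3R,3aS,7S,7aS)-7-bromo-3-[(4R,5R,8S)-8-bromo-7,7-dimethyl-2-oxo-1,3-dioxaspiro[4.5]decan-4-yl]-7a-methyloctahydro-4H-inden-4-one | CC1(C)C[C@]2(OC(=O)O[C@@H]2[C@@H]3CC[C@]4(C)[C@@H](Br)CCC(=O)[C@@H]34)CC[C@@H]1Br | intermediate
22 | (3R,3aS,4R,7S,7aS)-7-bromo-3-[(4R,5R,8S)-8-bromo-7,7-dimethyl-2-oxo-1,3-dioxaspiro[4.5]decan-4-yl]-4,7a-dimethyloctahydro-1H-inden-4-ol | CC1(C)C[C@]2(OC(=O)O[C@@H]2[C@@H]3CC[C@]4(C)[C@@H](Br)CC[C@@](C)(O)[C@@H]34)CC[C@@H]1Br | intermediate
23 | (3R,3aS,4R,7S,7aS)-7-bromo-3-{(R)-[(1R,4S)-4-bromo-1-hydroxy-3,3-dimethylcyclohexyl](hydroxy)methyl}-4,7a-dimethyloctahydro-1H-inden-4-ol | CC1(C)C[C@@](O)([C@H](O)[C@@H]2CC[C@]3(C)[C@@H](Br)CC[C@@](C)(O)[C@@H]23)CC[C@@H]1Br | target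

**Step count and risks**

Total step count: 17. Longest linear sequence: 16 (steps 1–10 and 12–17, from 1).

Steps most likely to fail:

1. Step 15 (proposed new method). The process at risk is unselective or sluggish bromonium transfer to the remote prenyl terminus (wrong face at C-4′, and with it C-1′), or elimination instead of carbonate capture. Fallback by known chemistry, setting out from 19: Shi epoxidation of the trisubstituted alkene (ketone antipode that gives the (S)-epoxide; Oxone, K2CO3, MeCN/DMM–buffer, 0 °C) should give tert-butyl (1R)-1-[(3′R,3a′S,7′S,7a′S)-7′-bromo-7a′-methyloctahydrospiro[1,3-dioxolane-2,4′-inden]-3′-yl]-4-[(2S)-3,3-dimethyloxiran-2-yl]-2-methylidenebutyl carbonate F1. Epoxide-initiated cation–olefin cyclisation with Boc capture (MeAlCl2 or BF3·OEt2, CH2Cl2, −78 °C) should give the equatorial alcohol (4R,5R,8S)-4-[(3′R,3a′S,7′S,7a′S)-7′-bromo-7a′-methyloctahydrospiro[1,3-dioxolane-2,4′-inden]-3′-yl]-8-hydroxy-7,7-dimethyl-1,3-dioxaspiro[4.5]decan-2-one F2, the C–O bond of the epoxide CH carbon being retained. Dess–Martin oxidation should give (4R,5R)-4-[(3′R,3a′S,7′S,7a′S)-7′-bromo-7a′-methyloctahydrospiro[1,3-dioxolane-2,4′-inden]-3′-yl]-7,7-dimethyl-1,3-dioxaspiro[4.5]decane-2,8-dione F3. L-Selectride (THF, −78 °C) should give the axial alcohol (4R,5R,8R)-4-[(3′R,3a′S,7′S,7a′S)-7′-bromo-7a′-methyloctahydrospiro[1,3-dioxolane-2,4′-inden]-3′-yl]-8-hydroxy-7,7-dimethyl-1,3-dioxaspiro[4.5]decan-2-one F4, and Appel bromination (CBr4, PPh3) with inversion comes back to the route at 20.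

2. Step 3. The process at risk is low reactivity of the α-methylated, γ,γ-dialkoxy enone toward the catalyst-bound Michael addition and erosion of enantioselectivity. Fallback, setting out from 3: CBS reduction ((R)-Me-CBS, BH3·SMe2, THF, −20 °C) should give (8S)-7-methyl-1,4-dioxaspiro[4.5]dec-6-en-8-ol F5. Johnson–Claisen rearrangement (MeC(OMe)3, cat. EtCO2H, xylene, 140 °C) should transfer the chirality suprafacially to C-6 and give methyl 2-[(6S)-7-methyl-1,4-dioxaspiro[4.5]dec-7-en-6-yl]acetate F6. Hydroboration–oxidation (BH3·THF, 0 °C; NaBO3) anti to the side chain should give methyl 2-[(6S,7R,8R)-8-hydroxy-7-methyl-1,4-dioxaspiro[4.5]decan-6-yl]acetate F7, and Dess–Martin oxidation methyl 2-[(6S,7R)-7-methyl-8-oxo-1,4-dioxaspiro[4.5]decan-6-yl]acetate F8. Thermodynamic silylation (TBSOTf, Et3N, CH2Cl2, 23 °C) toward the methyl-bearing carbon comes back to the route at 5.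

3. Step 6. The process at risk is E2 elimination or Wagner–Meerwein methyl shift outrunning SN2 at the neopentyl-type carbinol. Fallback that avoids substitution, setting out from 6: kinetic enolisation and triflation (KHMDS, PhNTf2, THF, −78 °C) should give methyl 2-[(6S,7S)-7-methyl-7-(prop-2-en-1-yl)-8-{[(trifluoromethyl)sulfonyl]oxy}-1,4-dioxaspiro[4.5]dec-8-en-6-yl]acetate F9. Pd-catalysed triflate–bromide exchange (KBr, biarylphosphine ligand, dioxane, 100 °C) should give methyl 2-[(6S,7S)-8-bromo-7-methyl-7-(prop-2-en-1-yl)-1,4-dioxaspiro[4.5]dec-8-en-6-yl]acetate F10. Lemieux–Johnson cleavage of the terminal alkene (cat. OsO4, NaIO4) should give methyl 2-[(6S,7S)-8-bromo-7-methyl-7-(2-oxoethyl)-1,4-dioxaspiro[4.5]dec-8-en-6-yl]acetate F11, and NaBH4 methyl 2-[(6S,7S)-8-bromo-7-(2-hydroxyethyl)-7-methyl-1,4-dioxaspiro[4.5]dec-8-en-6-yl]acetate F12. Hydrogen-atom-transfer hydrogenation of the vinyl bromide (Mn(dpm)3, PhSiH3, t-BuOOH, i-PrOH, 23 °C), with the hydrogen atom delivered to the α-bromo radical anti to the axial C-7 methyl so that bromine ends equatorial, comes back to the route at 10.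

Further compounds
F1 | step 15 | tert-butyl (1R)-1-[(3′R,3a′S,7′S,7a′S)-7′-bromo-7a′-methyloctahydrospiro[1,3-dioxolane-2,4′-inden]-3′-yl]-4-[(2S)-3,3-dimethyloxiran-2-yl]-2-methylidenebutyl carbonate | C=C(CC[C@@H]1OC1(C)C)[C@H](OC(=O)OC(C)(C)C)[C@@H]1CC[C@]2(C)[C@@H](Br)CCC3(OCCO3)[C@@H]12
F2 | step 15 | (4R,5R,8S)-4-[(3′R,3a′S,7′S,7a′S)-7′-bromo-7a′-methyloctahydrospiro[1,3-dioxolane-2,4′-inden]-3′-yl]-8-hydroxy-7,7-dimethyl-1,3-dioxaspiro[4.5]decan-2-one | CC1(C)C[C@]2(OC(=O)O[C@@H]2[C@@H]3CC[C@]4(C)[C@@H](Br)CCC5(OCCO5)[C@@H]34)CC[C@@H]1O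
F3 | step 15 | (4R,5R)-4-[(3′R,3a′S,7′S,7a′S)-7′-bromo-7a′-methyloctahydrospiro[1,3-dioxolane-2,4′-inden]-3′-yl]-7,7-dimethyl-1,3-dioxaspiro[4.5]decane-2,8-dione | CC1(C)C[C@]2(OC(=O)O[C@@H]2[C@@H]3CC[C@]4(C)[C@@H](Br)CCC5(OCCO5)[C@@H]34)CCC1=O
F4 | step 15 | (4R,5R,8R)-4-[(3′R,3a′S,7′S,7a′S)-7′-bromo-7a′-methyloctahydrospiro[1,3-dioxolane-2,4′-inden]-3′-yl]-8-hydroxy-7,7-dimethyl-1,3-dioxaspiro[4.5]decan-2-one | CC1(C)C[C@]2(OC(=O)O[C@@H]2[C@@H]3CC[C@]4(C)[C@@H](Br)CCC5(OCCO5)[C@@H]34)CC[C@H]1O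
F5 | step 3 | (8S)-7-methyl-1,4-dioxaspiro[4.5]dec-6-en-8-ol | CC1=CC2(OCCO2)CC[C@@H]1O
F6 | step 3 | methyl 2-[(6S)-7-methyl-1,4-dioxaspiro[4.5]dec-7-en-6-yl]acetate | COC(=O)C[C@@H]1C2(OCCO2)CCC=C1C
F7 | step 3 | methyl 2-[(6S,7R,8R)-8-hydroxy-7-methyl-1,4-dioxaspiro[4.5]decan-6-yl]acetate | COC(=O)C[C@@H]1C2(OCCO2)CC[C@@H](O)[C@@H]1C
F8 | step 3 | methyl 2-[(6S,7R)-7-methyl-8-oxo-1,4-dioxaspiro[4.5]decan-6-yl]acetate | COC(=O)C[C@@H]1C2(OCCO2)CCC(=O)[C@@H]1C
F9 | step 6 | methyl 2-[(6S,7S)-7-methyl-7-(prop-2-en-1-yl)-8-{[(trifluoromethyl)sulfonyl]oxy}-1,4-dioxaspiro[4.5]dec-8-en-6-yl]acetate | COC(=O)C[C@@H]1C2(OCCO2)CC=C(OS(=O)(=O)C(F)(F)F)[C@@]1(C)CC=C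
F10 | step 6 | methyl 2-[(6S,7S)-8-bromo-7-methyl-7-(prop-2-en-1-yl)-1,4-dioxaspiro[4.5]dec-8-en-6-yl]acetate | COC(=O)C[C@@H]1C2(OCCO2)CC=C(Br)[C@@]1(C)CC=C
F11 | step 6 | methyl 2-[(6S,7S)-8-bromo-7-methyl-7-(2-oxoethyl)-1,4-dioxaspiro[4.5]dec-8-en-6-yl]acetate | COC(=O)C[C@@H]1C2(OCCO2)CC=C(Br)[C@@]1(C)CC=O
F12 | step 6 | methyl 2-[(6S,7S)-8-bromo-7-(2-hydroxyethyl)-7-methyl-1,4-dioxaspiro[4.5]dec-8-en-6-yl]acetate | COC(=O)C[C@@H]1C2(OCCO2)CC=C(Br)[C@@]1(C)CCO
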